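**Retrosynthetic overview**
1. Rings: A = methoxy ring (C1 CH2CH2, C2 OAr, C3 OMe); B = meta-phenylene; C = phenol ring (C1 CH2CH2, C3 OAr, C4 OH); D = para-phenylene (C1 O, C4 CH2). Target 13 ⇐ benzyl ether 12 by hydrogenolysis.
2. 12 ⇐ open-chain bromo-styrene 10: the ring D C4–CH2 bond is made by a one-pot hydroboration/B-alkyl Suzuki–Miyaura macrocyclisation; the 18-membered ring is the only ring formed in the route and is formed last.
3. Enabling feature: the saturated CH2–CH2 bridge between ring A C1 and ring D C4. Its ring-D-bound CH2 is the anti-Markovnikov terminus of a vinyl group on ring A C1, and ring D C4 (para to the ether oxygen, unhindered) can carry Br; the two diaryl ether oxygens act as hinges.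
4. 10 ⇐ iodo-styrene 4 (rings A, B) + bromo-styrene 8 (rings C, D): the ring B–CH2CH2–ring C bridge is made by the same reaction run intermolecularly, iodide before bromide.
5. 4 ⇐ SNAr of 2-fluoro-3-methoxybenzaldehyde with 3-iodophenol, then methylenation; 8 ⇐ Chan–Lam coupling of 4-(benzyloxy)-3-hydroxybenzaldehyde with (4-bromophenyl)boronic acid, then methylenation.

Key step: step 6

Remark: 13 has no stereocentre and its 18-membered ring is taken to be conformationally mobile, so no stereocontrol is planned; compounds 1, 2, 5 and 6 are taken as commercial.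

**Route**

Step 1
Reactants: 1 2-fluoro-3-methoxybenzaldehyde; 2 3-iodophenol
Product: 3 2-(3-iodophenoxy)-3-methoxybenzaldehyde
Conditions: K2CO3 (1.5 equiv), DMF, 120 °C, N2
Reagents that add atoms: none
Why: Nucleophilic aromatic substitution (SNAr) should occur because the ortho formyl group stabilises the Meisenheimer adduct at the fluorine-bearing carbon of 1, fluoride is the best leaving group for addition–elimination, and the C–I bond of 2 is inert without copper or palladium.

Step 2
Reactants: 3 2-(3-iodophenoxy)-3-methoxybenzaldehyde
Product: 4 1-ethenyl-2-(3-iodophenoxy)-3-methoxybenzene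
Conditions: Ph3PCH3Br, KOtBu, THF, 0 °C to rt
Reagents that add atoms: methyltriphenylphosphonium bromide, C[P+](c1ccccc1)(c1ccccc1)c1ccccc1.[Br-]
Why: Wittig methylenation with the non-stabilised ylide should convert the aryl aldehyde into the terminal styrene without touching the aryl iodide or the diaryl ether.

Step 3
Reactants: 5 4-(benzyloxy)-3-hydroxybenzaldehyde; 6 (4-bromophenyl)boronic acid
Product: 7 4-(benzyloxy)-3-(4-bromophenoxy)benzaldehyde
Conditions: 6 (2 equiv), Cu(OAc)2 (1.0 equiv, kept divalent by O2), pyridine (5 equiv), 4 Å MS, CH2Cl2, dry air, rt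
Reagents that add atoms: none
Why: Chan–Lam oxidative O-arylation should join the phenoxide and the aryl group of 6 on copper and form the diaryl ether by reductive elimination from a trivalent copper intermediate at room temperature, where the aldehyde, the benzyl ether and the C–Br bond are spectators.

Step 4
Reactants: 7 4-(benzyloxy)-3-(4-bromophenoxy)benzaldehyde
Product: 8 1-(benzyloxy)-2-(4-bromophenoxy)-4-ethenylbenzene
Conditions: Ph3PCH3Br, KOtBu, THF, 0 °C to rt
Reagents that add atoms: methyltriphenylphosphonium bromide, C[P+](c1ccccc1)(c1ccccc1)c1ccccc1.[Br-]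
Why: Wittig methylenation as in step 2 should give the styrene, the aryl bromide and benzyl ether being stable to the ylide.

Step 5
Reactants: 8 1-(benzyloxy)-2-(4-bromophenoxy)-4-ethenylbenzene; 4 1-ethenyl-2-(3-iodophenoxy)-3-methoxybenzene
Product: 10 1-(benzyloxy)-2-(4-bromophenoxy)-4-{2-[3-(2-ethenyl-6-methoxyphenoxy)phenyl]ethyl}benzene (open-chain bromo-styrene), via B-alkyl-9-BBN 9 (not isolated)
Conditions: 8 (1.15 equiv), 9-BBN dimer (1.1 equiv B–H), THF, 0 °C to rt; then aq K3PO4 (3 M), 4 (1.0 equiv), PdCl2(dppf) (5 mol %), DMF, rt
Reagents that add atoms: none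
Why: Hydroboration/B-alkyl Suzuki–Miyaura cross-coupling should work because 9-BBN places boron on the terminal carbon of styrene 8, zerovalent palladium inserts at room temperature into the C–I bond of 4 far faster than into the electron-rich ring D C–Br bond, and the vinyl group of 4 survives since all B–H is consumed by the slight excess of 8 before 4 is added and Heck arylation is slow at this temperature.

Step 6
Reactants: 10 1-(benzyloxy)-2-(4-bromophenoxy)-4-{2-[3-(2-ethenyl-6-methoxyphenoxy)phenyl]ethyl}benzene
Product: 12 O-benzyl macrocycle (13 carrying a benzyl ether at ring C C4), via B-alkyl-9-BBN 11 (not isolated)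
Conditions: 9-BBN dimer (1.5 equiv B–H), THF, 0 °C to rt; then syringe-pump addition (12 h) to PdCl2(dppf) (15 mol %), AsPh3 (30 mol %), Cs2CO3 (4 equiv), DMF/THF/H2O, 60 °C, final concentration about 1 mM
Reagents that add atoms: none
Why: 9-BBN should add across the ring A vinyl group with boron on the terminal carbon to give primary alkylborane 11; zerovalent palladium then inserts into the ring D C–Br bond, the base-activated borate transfers its primary alkyl group to palladium, and C(sp2)–C(sp3) reductive elimination forms the ring D C4–CH2 bond. The closest known reaction type is the hydroboration/B-alkyl Suzuki–Miyaura macrocyclisation used to close carbocyclic macrocycles and cyclophanes at an sp2–sp3 bond. The single ring closed is the 18-membered bis(bibenzyl) macrocycle, which closes end to end through a 19-membered palladacycle that contracts on reductive elimination; rings A to D are already present. No stereocentre is formed and the product is achiral. The selectivities needed are terminal hydroboration (secured by the monosubstituted styrene and the bulk of 9-BBN), reductive elimination over β-hydride elimination (secured by the wide-bite-angle dppf ligand), and cyclisation over oligomerisation (secured by high dilution, by the two diaryl ether hinges and the flexible ring B–ring C ethylene bridge that let the chain ends meet without strain, and by the unhindered para position of ring D). The bridge is delivered at the saturated oxidation level, so no alkene reduction is needed after ring closure.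

Step 7
Reactants: 12 O-benzyl macrocycle
Product: 13 target macrocycle (CNP0309263.0)
Conditions: H2 (1 atm), Pd/C (10 wt % Pd), EtOAc/MeOH, rt
Reagents that add atoms: none
Why: Catalytic hydrogenolysis of the benzyl ether should free the ring C phenol while the methyl ether, both diaryl ethers and the saturated bridges stay inert, and no stereocentre is present.

**Compound list**
1 | 2-fluoro-3-methoxybenzaldehyde | COc1cccc(C=O)c1F | starting material
2 | 3-iodophenol | Oc1cccc(I)c1 | starting material
3 | 2-(3-iodophenoxy)-3-methoxybenzaldehyde | COc1cccc(C=O)c1Oc1cccc(I)c1 | intermediate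
4 | 1-ethenyl-2-(3-iodophenoxy)-3-methoxybenzene | COc1cccc(C=C)c1Oc1cccc(I)c1 | intermediate
5 | 4-(benzyloxy)-3-hydroxybenzaldehyde | O=Cc1ccc(OCc2ccccc2)c(O)c1 | starting material
6 | (4-bromophenyl)boronic acid | OB(O)c1ccc(Br)cc1 | starting material
7 | 4-(benzyloxy)-3-(4-bromophenoxy)benzaldehyde | O=Cc1ccc(OCc2ccccc2)c(Oc2ccc(Br)cc2)c1 | intermediate
8 | 1-(benzyloxy)-2-(4-bromophenoxy)-4-ethenylbenzene | C=Cc1ccc(OCc2ccccc2)c(Oc2ccc(Br)cc2)c1 | intermediate
9 | 9-{2-[4-(benzyloxy)-3-(4-bromophenoxy)phenyl]ethyl}-9-borabicyclo[3.3.1]nonane (not isolated) | B1(CCc2ccc(OCc3ccccc3)c(Oc3ccc(Br)cc3)c2)C2CCCC1CCC2 | intermediate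
10 | 1-(benzyloxy)-2-(4-bromophenoxy)-4-{2-[3-(2-ethenyl-6-methoxyphenoxy)phenyl]ethyl}benzene | COc1cccc(C=C)c1Oc1cccc(CCc2ccc(OCc3ccccc3)c(Oc3ccc(Br)cc3)c2)c1 | intermediate
11 | 9-{2-[2-(3-{2-[4-(benzyloxy)-3-(4-bromophenoxy)phenyl]ethyl}phenoxy)-3-methoxyphenyl]ethyl}-9-borabicyclo[3.3.1]nonane (not isolated) | COc1cccc(CCB2C3CCCC2CCC3)c1Oc1cccc(CCc2ccc(OCc3ccccc3)c(Oc3ccc(Br)cc3)c2)c1 | intermediate
12 | O-benzyl macrocycle (13 with the ring C hydroxyl as benzyl ether) | COc1cccc2c1Oc1cccc(c1)CCc1ccc(OCc3ccccc3)c(c1)Oc1ccc(cc1)CC2 | intermediate
13 | target macrocycle: 18-membered bis(bibenzyl) with OMe at ring A C3 and OH at ring C C4 | COc1cccc2c1Oc1cccc(c1)CCc1ccc(O)c(c1)Oc1ccc(cc1)CC2 | target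

**Totals and risks**
Total step count: 7. Longest linear sequence: 5 steps (1, 2, 5, 6, 7 or 3, 4, 5, 6, 7).

Steps most likely to fail:

1. Step 6. Intermolecular coupling may outpace ring closure and give oligomers, or the alkylpalladium intermediate may undergo β-hydride elimination and return open-chain material; a more electron-rich ligand would be the first adjustment. The fallback sets out from 10 and returns at 13. An intramolecular Mizoroki–Heck macrocyclisation of 10 (Pd(OAc)2, P(o-tol)3, K2CO3, n-Bu4NBr, DMF, 100 °C, high dilution) should form the same ring D C4–carbon bond at the alkene oxidation level and give the benzyl-protected (E)-stilbene macrocycle F1. Hydrogenation of F1 (H2, Pd/C, EtOAc/MeOH) should then saturate the stilbene and cleave the benzyl ether in one operation to give 13.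

2. Step 5. The spectator vinyl group of 4 may be consumed by stray hydroboration or Heck arylation, or iodide-over-bromide selectivity may erode and give oligomers. The fallback sets out from 8 (through borane 9) and 3 and returns at 10. Borane 9 is coupled with the vinyl-free iodo-aldehyde 3 under the same iodide-selective catalysis to give the open-chain aldehyde 2-(3-{2-[4-(benzyloxy)-3-(4-bromophenoxy)phenyl]ethyl}phenoxy)-3-methoxybenzaldehyde F2. Wittig methylenation of F2 (Ph3PCH3Br, KOtBu, THF) then installs the ring A vinyl group only after the coupling and gives 10.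

3. Step 3. The oxidative coupling may stall because protodeboronation and homocoupling use up the boronic acid while the hindered, electron-poor phenol binds copper slowly. The fallback sets out from 5 and returns at 7. A redox-neutral Ullmann-type O-arylation of 5 with commercial 1-bromo-4-iodobenzene (CuI, N,N-dimethylglycine, Cs2CO3, dioxane, 90 °C) should react selectively at the C–I bond and give 7 directly; this fallback makes no compound outside the list (F0).

Further compounds
F1 | step 6 | benzyl-protected (E)-stilbene macrocycle (12 with a ring A–CH=CH–ring D bridge) | COc1cccc(/C=C/c2ccc(Oc3cc(CCc4cccc(O5)c4)ccc3OCc3ccccc3)cc2)c15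
F2 | step 5 | 2-(3-{2-[4-(benzyloxy)-3-(4-bromophenoxy)phenyl]ethyl}phenoxy)-3-methoxybenzaldehyde | COc1cccc(C=O)c1Oc1cccc(CCc2ccc(OCc3ccccc3)c(Oc3ccc(Br)cc3)c2)c1
F0 | step 3 | none | none
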